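**Plan**

- Retrosynthetic cuts: the ester bond between the C3 carboxyl and O5 of shikimate; the C4–vinyl bond of the acrylic acid; the O1–C2 bond of the dihydrobenzofuran; and, together, C2–C3 plus a temporary C2–O(acyl) bond.
- Enabling feature: C2 (bearing O1 and the catechol ring) and C3 (bearing the carboxyl and the benzofuran arene) are vicinal and cis, which is the pattern of a cis-3,4-diaryl-oxetan-2-one; O1 is a phenol oxygen ortho on the C3 aryl, placed to displace the lactone oxygen at C2.
- Forward order: the oxetanone ring is closed first by a catalytic asymmetric ketene–aldehyde [2+2] (step 8); fluoride then frees the ortho phenoxide, which opens the lactone at C2 and closes the furan ring (step 9); the acrylate, the shikimate ester and one acidic deprotection follow.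
- Stereochemistry: the alkaloid catalyst sets both lactone centres cis in step 8; the ring switch inverts C2 once, turning the cis (3R,4R) lactone into the cis (2S,3R) dihydrobenzofuran; the shikimate centres come from shikimic acid; the E alkene comes from the olefination.
- Design choice: the acrylate is attached only after the ring switch, so the ketene aryl carries a single ortho substituent and its enolate carbon stays accessible.

Key step: step 8

Assumption: O-trimethylsilylquinine is taken to give the (3R,4R) lactone, by analogy with the sense of induction of this catalyst family with alkyl ketenes; if the opposite sense is found, O-trimethylsilylquinidine takes its place.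

**Route**

Step 1
Reactants: 1 2-(allyloxy)phenol
Product: 2 1-(allyloxy)-2-(methoxymethoxy)benzene
Conditions: MOMCl, iPr2NEt, CH2Cl2, 0 °C to rt
Reagents that add atoms: chloromethyl methyl ether, COCCl
Why: O-alkylation of the phenol by the reactive chloromethyl ether under amine base should be clean, the allyl ether being inert.

Step 2
Reactants: 2 1-(allyloxy)-2-(methoxymethoxy)benzene
Product: 4 2-allyl-6-(methoxymethoxy)phenol, via 6-allyl dienone 3 (not isolated)
Conditions: N,N-diethylaniline, 190 °C, sealed tube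
Reagents that add atoms: none
Why: Aromatic Claisen rearrangement, in which the [3,3] shift goes to the only free ortho position and the dienone tautomerises to the phenol, while the basic solvent protects the MOM acetal.

Step 3
Reactants: 4 2-allyl-6-(methoxymethoxy)phenol
Product: 5 (2-allyl-6-(methoxymethoxy)phenoxy)(tert-butyl)dimethylsilane
Conditions: TBSCl, imidazole, DMF, rt to 40 °C
Reagents that add atoms: tert-butyldimethylsilyl chloride, CC(C)(C)[Si](C)(C)Cl
Why: Imidazole-promoted silylation of the phenol installs the fluoride-labile mask of the future O1.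

Step 4
Reactants: 5 (2-allyl-6-(methoxymethoxy)phenoxy)(tert-butyl)dimethylsilane
Product: 7 2-[2-(tert-butyldimethylsilyloxy)-3-(methoxymethoxy)phenyl]acetaldehyde, via diol 6 (not isolated)
Conditions: OsO4 (2 mol%), NaIO4 (4 equiv), 2,6-lutidine, dioxane/H2O (3:1), rt; crude aldehyde used directly
Reagents that add atoms: osmium tetroxide, O=[Os](=O)(=O)=O; sodium periodate (terminal oxidant and oxygen source), [Na+].[O-]I(=O)(=O)=O
Why: Lemieux–Johnson cleavage, in which the only alkene is dihydroxylated and the glycol is cut by periodate, the lutidine buffer holding back over-oxidation.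

Step 5
Reactants: 7 2-[2-(tert-butyldimethylsilyloxy)-3-(methoxymethoxy)phenyl]acetaldehyde
Product: 8 2-[2-(tert-butyldimethylsilyloxy)-3-(methoxymethoxy)phenyl]acetic acid
Conditions: NaClO2, NaH2PO4, 2-methyl-2-butene, t-BuOH/H2O, 0 °C to rt
Reagents that add atoms: sodium chlorite, [Na+].[O-]Cl=O
Why: Pinnick oxidation at about pH 4 converts the aldehyde to the acid without touching the aryl silyl ether or the MOM acetal, the alkene scavenger removing hypochlorite.

Step 6
Reactants: 8 2-[2-(tert-butyldimethylsilyloxy)-3-(methoxymethoxy)phenyl]acetic acid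
Product: 9 2-[2-(tert-butyldimethylsilyloxy)-3-(methoxymethoxy)phenyl]acetyl chloride
Conditions: 1-chloro-N,N,2-trimethylprop-1-en-1-amine (1.1 equiv), CH2Cl2, 0 °C to rt; amide co-product removed under high vacuum; used at once
Reagents that add atoms: 1-chloro-N,N,2-trimethylprop-1-en-1-amine, CC(C)=C(Cl)N(C)C
Why: The alpha-chloroenamine makes the acid chloride under neutral conditions, with no HCl that would endanger the MOM acetal.

Step 7
Reactants: 10 3,4-dihydroxybenzaldehyde
Product: 11 3,4-bis(tert-butoxycarbonyloxy)benzaldehyde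
Conditions: Boc2O (2.3 equiv), DMAP (5 mol%), THF, 0 °C to rt
Reagents that add atoms: di-tert-butyl dicarbonate, CC(C)(C)OC(=O)OC(=O)OC(C)(C)C
Why: DMAP-catalysed O-acylation of both phenols gives the bis-carbonate, which raises the electrophilicity of the aldehyde and later keeps the 4-aryl lactone from ionising.

Step 8
Reactants: 9 2-[2-(tert-butyldimethylsilyloxy)-3-(methoxymethoxy)phenyl]acetyl chloride; 11 3,4-bis(tert-butoxycarbonyloxy)benzaldehyde
Product: 13 (3R,4R)-4-[3,4-bis(tert-butoxycarbonyloxy)phenyl]-3-[2-(tert-butyldimethylsilyloxy)-3-(methoxymethoxy)phenyl]oxetan-2-one (cis), via arylketene 12 (not isolated)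
Conditions: O-trimethylsilylquinine (15 mol%), LiClO4 (2 equiv), iPr2NEt (2.5 equiv), CH2Cl2/Et2O (2:1), −78 °C; 9 (1.5 equiv) added over 4 h
Reagents that add atoms: none
Why: iPr2NEt dehydrochlorinates 9 to ketene 12, the quinuclidine nitrogen adds to its central carbon anti to the aryl group, and the resulting Z ammonium enolate attacks the LiClO4-activated aldehyde 11 through a closed, lithium-bridged chair-like transition state; the aldolate then closes the oxetanone by 4-exo-trig acyl substitution at the acylammonium carbon and releases the catalyst. The closest known reaction is the cinchona alkaloid/LiClO4-catalysed acyl halide–aldehyde cyclocondensation of alkyl-substituted acid chlorides, which gives cis-3,4-disubstituted beta-lactones. C3 is controlled by the alkaloid, which shields one face of the enolate, and C4 by the closed transition state with the aldehyde aryl group equatorial, so the Z enolate should give the cis (3R,4R) lactone. The step needs cross-reaction to win over ketene dimerisation and a lactone that survives: slow addition keeps the ketene concentration low, the two carbonates make 11 a strong electrophile and stop the 4-aryl lactone from ionising or losing CO2, and the ketene aryl has only one ortho substituent, which can turn away from the incoming aldehyde.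

Step 9
Reactants: 13 (3R,4R)-4-[3,4-bis(tert-butoxycarbonyloxy)phenyl]-3-[2-(tert-butyldimethylsilyloxy)-3-(methoxymethoxy)phenyl]oxetan-2-one
Product: 15 (2S,3R)-2-[3,4-bis(tert-butoxycarbonyloxy)phenyl]-7-(methoxymethoxy)-2,3-dihydro-1-benzofuran-3-carboxylic acid (2,3-cis), via lactone phenoxide 14 (not isolated)
Conditions: Bu4NF (1.05 equiv), THF, −40 to 0 °C; then cold 0.5 M HCl
Reagents that add atoms: none
Why: Proposed new method: fluoride cleaves the aryl silyl ether, and the naked phenoxide 14, held ortho on the C3 aryl, should attack the benzylic lactone C4 anti to the departing carboxylate (5-exo-tet, alkyl–oxygen cleavage), so that this carbon is inverted, the cis-lactone becomes the cis-dihydrobenzofuran and C3 ends as a carboxylate that cannot enolise; addition to the lactone carbonyl is expected to be unproductive because the tetrahedral adduct expels phenoxide in preference to alkoxide, and the carbonate-deactivated aryl keeps the opening SN2. The closest known reactions are the intermolecular alkyl–oxygen openings of beta-lactones by phenoxides, azide and sulfonamide anions, which go with inversion at C4.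

Step 10
Reactants: 15 (2S,3R)-2-[3,4-bis(tert-butoxycarbonyloxy)phenyl]-7-(methoxymethoxy)-2,3-dihydro-1-benzofuran-3-carboxylic acid; 16 tert-butyl acrylate
Product: 17 (2S,3R)-2-[3,4-bis(tert-butoxycarbonyloxy)phenyl]-4-[(E)-3-tert-butoxy-3-oxoprop-1-en-1-yl]-7-(methoxymethoxy)-2,3-dihydro-1-benzofuran-3-carboxylic acid
Conditions: Pd(OAc)2 (5 mol%), N-acetyl-L-isoleucine (10 mol%), KHCO3 (2 equiv), O2 (1 atm), tert-amyl alcohol, 85 °C; dilute HCl work-up
Reagents that add atoms: none
Why: Carboxylate-directed ortho C–H olefination (oxidative Heck type, amino-acid ligand, divalent palladium regenerated by O2), known for 2-aryl-2,3-dihydrobenzofuran-3-carboxylic acids, can only form its six-membered palladacycle at C4–H, gives the E alkene by beta-hydride elimination and leaves the potassium carboxylate at C3 configurationally intact.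

Step 11
Reactants: 18 shikimic acid
Product: 19 3,4-O-isopropylideneshikimic acid
Conditions: 2,2-dimethoxypropane, TsOH (cat.), acetone, rt
Reagents that add atoms: 2,2-dimethoxypropane, COC(C)(C)OC
Why: Acid-catalysed transketalisation engages only the cis 3,4-diol and leaves the trans-disposed C5 hydroxyl free.

Step 12
Reactants: 19 3,4-O-isopropylideneshikimic acid
Product: 20 tert-butyl 3,4-O-isopropylideneshikimate
Conditions: Me2NCH(OtBu)2, toluene, 80 °C
Reagents that add atoms: N,N-dimethylformamide di-tert-butyl acetal, CN(C)C(OC(C)(C)C)OC(C)(C)C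
Why: The formamide acetal tert-butylates the carboxylic acid selectively through its carboxylate/alkoxyiminium ion pair and leaves the secondary alcohol untouched.

Step 13
Reactants: 17 the C4-olefinated cis acid; 20 tert-butyl 3,4-O-isopropylideneshikimate
Product: 22 tert-butyl 5-O-{[(2S,3R)-2-[3,4-bis(tert-butoxycarbonyloxy)phenyl]-4-[(E)-3-tert-butoxy-3-oxoprop-1-en-1-yl]-7-(methoxymethoxy)-2,3-dihydro-1-benzofuran-3-yl]carbonyl}-3,4-O-isopropylideneshikimate, via O-acylisourea 21 (not isolated)
Conditions: N,N'-diisopropylcarbodiimide (1.2 equiv), DMAP (0.1 equiv), 20 (1.2 equiv), CH2Cl2, −20 to 0 °C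
Reagents that add atoms: none
Why: Steglich esterification of the only free hydroxyl of 20, run cold with substoichiometric DMAP so that the acylpyridinium is trapped before the cis C3 centre can epimerise through its enol.

Step 14
Reactants: 22 the fully protected ester
Product: 23 5-O-{[(2S,3R)-4-[(E)-2-carboxyethenyl]-2-(3,4-dihydroxyphenyl)-7-hydroxy-2,3-dihydro-1-benzofuran-3-yl]carbonyl}shikimic acid (CNP0312618.1)
Conditions: TFA/CH2Cl2/H2O (10:10:1), 0 °C to rt, short exposure; reverse-phase chromatography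
Reagents that add atoms: none
Why: One acidolysis should remove every protecting group (tert-butyl carbonates and esters by alkyl–oxygen cleavage, MOM and isopropylidene acetals by hydrolysis), while the electron-withdrawing ester at C3 disfavours ionisation at C2 during the brief treatment.

**Compound list**

1 | 2-(allyloxy)phenol | C=CCOc1ccccc1O | starting material
2 | 1-(allyloxy)-2-(methoxymethoxy)benzene | C=CCOc1ccccc1OCOC | intermediate
3 | 6-allyl-2-(methoxymethoxy)cyclohexa-2,4-dien-1-one | C=CCC1C=CC=C(OCOC)C1=O | intermediate (not isolated)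
4 | 2-allyl-6-(methoxymethoxy)phenol | C=CCc1cccc(OCOC)c1O | intermediate
5 | (2-allyl-6-(methoxymethoxy)phenoxy)(tert-butyl)dimethylsilane | C=CCc1cccc(OCOC)c1O[Si](C)(C)C(C)(C)C | intermediate
6 | 3-[2-(tert-butyldimethylsilyloxy)-3-(methoxymethoxy)phenyl]propane-1,2-diol (racemic) | OCC(O)Cc1cccc(OCOC)c1O[Si](C)(C)C(C)(C)C | intermediate (not isolated)
7 | 2-[2-(tert-butyldimethylsilyloxy)-3-(methoxymethoxy)phenyl]acetaldehyde | O=CCc1cccc(OCOC)c1O[Si](C)(C)C(C)(C)C | intermediate
8 | 2-[2-(tert-butyldimethylsilyloxy)-3-(methoxymethoxy)phenyl]acetic acid | O=C(O)Cc1cccc(OCOC)c1O[Si](C)(C)C(C)(C)C | intermediate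
9 | 2-[2-(tert-butyldimethylsilyloxy)-3-(methoxymethoxy)phenyl]acetyl chloride | O=C(Cl)Cc1cccc(OCOC)c1O[Si](C)(C)C(C)(C)C | intermediate
10 | 3,4-dihydroxybenzaldehyde | O=Cc1ccc(O)c(O)c1 | starting material
11 | 3,4-bis(tert-butoxycarbonyloxy)benzaldehyde | O=Cc1ccc(OC(=O)OC(C)(C)C)c(OC(=O)OC(C)(C)C)c1 | intermediate
12 | [2-(tert-butyldimethylsilyloxy)-3-(methoxymethoxy)phenyl]ketene | O=C=Cc1cccc(OCOC)c1O[Si](C)(C)C(C)(C)C | intermediate (not isolated)
13 | (3R,4R)-4-[3,4-bis(tert-butoxycarbonyloxy)phenyl]-3-[2-(tert-butyldimethylsilyloxy)-3-(methoxymethoxy)phenyl]oxetan-2-one | COCOc1cccc([C@H]2C(=O)O[C@H]2c3ccc(OC(=O)OC(C)(C)C)c(OC(=O)OC(C)(C)C)c3)c1O[Si](C)(C)C(C)(C)C | intermediate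
14 | tetrabutylammonium 2-{(3R,4R)-4-[3,4-bis(tert-butoxycarbonyloxy)phenyl]-2-oxooxetan-3-yl}-6-(methoxymethoxy)phenoxide | COCOc1cccc([C@H]2C(=O)O[C@H]2c3ccc(OC(=O)OC(C)(C)C)c(OC(=O)OC(C)(C)C)c3)c1[O-].CCCC[N+](CCCC)(CCCC)CCCC | intermediate (not isolated)
15 | (2S,3R)-2-[3,4-bis(tert-butoxycarbonyloxy)phenyl]-7-(methoxymethoxy)-2,3-dihydro-1-benzofuran-3-carboxylic acid | c1ccc(OCOC)c2c1[C@@H](C(=O)O)[C@@H](c3ccc(OC(=O)OC(C)(C)C)c(OC(=O)OC(C)(C)C)c3)O2 | intermediate
16 | tert-butyl acrylate | C=CC(=O)OC(C)(C)C | starting material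
17 | (2S,3R)-2-[3,4-bis(tert-butoxycarbonyloxy)phenyl]-4-[(E)-3-tert-butoxy-3-oxoprop-1-en-1-yl]-7-(methoxymethoxy)-2,3-dihydro-1-benzofuran-3-carboxylic acid | CC(C)(C)OC(=O)/C=C/c1ccc(OCOC)c2c1[C@@H](C(=O)O)[C@@H](c3ccc(OC(=O)OC(C)(C)C)c(OC(=O)OC(C)(C)C)c3)O2 | intermediate
18 | shikimic acid | O[C@@H]1CC(C(=O)O)=C[C@@H](O)[C@H]1O | starting material
19 | 3,4-O-isopropylideneshikimic acid | O[C@@H]1CC(C(=O)O)=C[C@H]2OC(C)(C)O[C@@H]12 | intermediate
20 | tert-butyl 3,4-O-isopropylideneshikimate | O[C@@H]1CC(C(=O)OC(C)(C)C)=C[C@H]2OC(C)(C)O[C@@H]12 | intermediate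
21 | O-acylisourea of 17 with N,N'-diisopropylcarbodiimide | CC(C)(C)OC(=O)/C=C/c1ccc(OCOC)c2c1[C@@H](C(=O)OC(=NC(C)C)NC(C)C)[C@@H](c3ccc(OC(=O)OC(C)(C)C)c(OC(=O)OC(C)(C)C)c3)O2 | intermediate (not isolated)
22 | tert-butyl 5-O-acyl-3,4-O-isopropylideneshikimate (acyl = the (2S,3R) dihydrobenzofuran-3-carbonyl group of 17) | CC(C)(C)OC(=O)/C=C/c1ccc(OCOC)c2c1[C@@H](C(=O)O[C@@H]1CC(C(=O)OC(C)(C)C)=C[C@H]3OC(C)(C)O[C@@H]13)[C@@H](c4ccc(OC(=O)OC(C)(C)C)c(OC(=O)OC(C)(C)C)c4)O2 | intermediate
23 | 5-O-{[(2S,3R)-4-[(E)-2-carboxyethenyl]-2-(3,4-dihydroxyphenyl)-7-hydroxy-2,3-dihydro-1-benzofuran-3-yl]carbonyl}shikimic acid | O=C(O)/C=C/c1ccc(O)c2c1[C@@H](C(=O)O[C@@H]1CC(C(=O)O)=C[C@@H](O)[C@H]1O)[C@@H](c1ccc(O)c(O)c1)O2 | target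

**Step count and risks**

Total: 14 steps. Longest linear sequence: 11 steps (steps 1–6, 8, 9, 10, 13, 14) from 2-(allyloxy)phenol.

Steps most likely to fail:

1. Step 9 (the proposed ring switch). The phenoxide may add to the lactone carbonyl instead of C4, which would lead to trans-lactonisation and retro-aldol fragmentation. It may also shuttle the C3 proton and epimerise the lactone before it opens, or the carbonates may be lost to fluoride. The fallback uses known chemistry, sets out from 13 and returns at 15. La(OtBu)3-catalysed alcoholysis with allyl alcohol in THF opens the lactone at the acyl carbon with retention and should give allyl (2R,3R)-3-[3,4-bis(tert-butoxycarbonyloxy)phenyl]-2-[2-(tert-butyldimethylsilyloxy)-3-(methoxymethoxy)phenyl]-3-hydroxypropanoate F1. HF·pyridine in THF removes the silyl group without forming a phenoxide and gives the phenol, allyl (2R,3R)-3-[3,4-bis(tert-butoxycarbonyloxy)phenyl]-3-hydroxy-2-[2-hydroxy-3-(methoxymethoxy)phenyl]propanoate F2. Mitsunobu cyclodehydration (PPh3, diisopropyl azodicarboxylate, THF, 0 °C) closes O1–C2 with inversion to allyl (2S,3R)-2-[3,4-bis(tert-butoxycarbonyloxy)phenyl]-7-(methoxymethoxy)-2,3-dihydro-1-benzofuran-3-carboxylate F3. Neutral deallylation with zerovalent palladium (Pd(PPh3)4, PhSiH3, CH2Cl2) then gives acid 15.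

2. Step 8. Dimerisation of the aryl ketene may outrun the cross-cycloaddition, or facial and cis selectivity may be poor for the aryl ketene/aryl aldehyde pair. The fallback replaces catalysis by an auxiliary-controlled aldol and lactonisation; it sets out from 9 and 11 and returns at 13. Acid chloride 9 acylates lithiated (R)-4-benzyl-1,3-oxazolidin-2-one (n-BuLi, THF, −78 °C) to give (R)-4-benzyl-3-{2-[2-(tert-butyldimethylsilyloxy)-3-(methoxymethoxy)phenyl]acetyl}-1,3-oxazolidin-2-one F4. A boron-mediated Evans syn-aldol reaction with 11 (Bu2BOTf, iPr2NEt, CH2Cl2, −78 °C) should give the (2R,3R) syn adduct, (R)-4-benzyl-3-{(2R,3R)-3-[3,4-bis(tert-butoxycarbonyloxy)phenyl]-2-[2-(tert-butyldimethylsilyloxy)-3-(methoxymethoxy)phenyl]-3-hydroxypropanoyl}-1,3-oxazolidin-2-one F5. Brief LiOH/H2O2 treatment at 0 °C removes the auxiliary, the hindered tert-butyl carbonates being expected to persist, and gives (2R,3R)-3-[3,4-bis(tert-butoxycarbonyloxy)phenyl]-2-[2-(tert-butyldimethylsilyloxy)-3-(methoxymethoxy)phenyl]-3-hydroxypropanoic acid F6. Carboxyl activation with PhSO2Cl in pyridine at 0 °C lactonises with retention at the carbinol carbon to 13.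

3. Step 13. The activated acyl species may enolise and epimerise C3 from cis to trans, or the hindered C5 hydroxyl may acylate too slowly. The fallback avoids acyl activation by making the carboxylate the nucleophile; it sets out from 20 (with 17) and returns at 22. Mitsunobu inversion of 20 with 4-nitrobenzoic acid (PPh3, diisopropyl azodicarboxylate, THF) gives tert-butyl 5-epi-5-O-(4-nitrobenzoyl)-3,4-O-isopropylideneshikimate F7. Methanolysis (K2CO3, MeOH, 0 °C) gives tert-butyl 5-epi-3,4-O-isopropylideneshikimate F8. A second Mitsunobu reaction of F8 with acid 17 inverts C5 back to the natural configuration and gives 22.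

**Further compounds**

F1 | step 9 | allyl (2R,3R)-3-[3,4-bis(tert-butoxycarbonyloxy)phenyl]-2-[2-(tert-butyldimethylsilyloxy)-3-(methoxymethoxy)phenyl]-3-hydroxypropanoate | C=CCOC(=O)[C@H](c1cccc(OCOC)c1O[Si](C)(C)C(C)(C)C)[C@@H](O)c1ccc(OC(=O)OC(C)(C)C)c(OC(=O)OC(C)(C)C)c1
F2 | step 9 | allyl (2R,3R)-3-[3,4-bis(tert-butoxycarbonyloxy)phenyl]-3-hydroxy-2-[2-hydroxy-3-(methoxymethoxy)phenyl]propanoate | C=CCOC(=O)[C@H](c1cccc(OCOC)c1O)[C@@H](O)c1ccc(OC(=O)OC(C)(C)C)c(OC(=O)OC(C)(C)C)c1
F3 | step 9 | allyl (2S,3R)-2-[3,4-bis(tert-butoxycarbonyloxy)phenyl]-7-(methoxymethoxy)-2,3-dihydro-1-benzofuran-3-carboxylate | c1ccc(OCOC)c2c1[C@@H](C(=O)OCC=C)[C@@H](c3ccc(OC(=O)OC(C)(C)C)c(OC(=O)OC(C)(C)C)c3)O2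
F4 | step 8 | (R)-4-benzyl-3-{2-[2-(tert-butyldimethylsilyloxy)-3-(methoxymethoxy)phenyl]acetyl}-1,3-oxazolidin-2-one | O=C(Cc1cccc(OCOC)c1O[Si](C)(C)C(C)(C)C)N1[C@H](Cc2ccccc2)COC1=O
F5 | step 8 | (R)-4-benzyl-3-{(2R,3R)-3-[3,4-bis(tert-butoxycarbonyloxy)phenyl]-2-[2-(tert-butyldimethylsilyloxy)-3-(methoxymethoxy)phenyl]-3-hydroxypropanoyl}-1,3-oxazolidin-2-one | O=C([C@H](c1cccc(OCOC)c1O[Si](C)(C)C(C)(C)C)[C@@H](O)c1ccc(OC(=O)OC(C)(C)C)c(OC(=O)OC(C)(C)C)c1)N1[C@H](Cc2ccccc2)COC1=O
F6 | step 8 | (2R,3R)-3-[3,4-bis(tert-butoxycarbonyloxy)phenyl]-2-[2-(tert-butyldimethylsilyloxy)-3-(methoxymethoxy)phenyl]-3-hydroxypropanoic acid | OC(=O)[C@H](c1cccc(OCOC)c1O[Si](C)(C)C(C)(C)C)[C@@H](O)c1ccc(OC(=O)OC(C)(C)C)c(OC(=O)OC(C)(C)C)c1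
F7 | step 13 | tert-butyl 5-epi-5-O-(4-nitrobenzoyl)-3,4-O-isopropylideneshikimate | O=C(O[C@H]1CC(C(=O)OC(C)(C)C)=C[C@H]2OC(C)(C)O[C@@H]12)c1ccc([N+](=O)[O-])cc1
F8 | step 13 | tert-butyl 5-epi-3,4-O-isopropylideneshikimate | O[C@H]1CC(C(=O)OC(C)(C)C)=C[C@H]2OC(C)(C)O[C@@H]12
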